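**Retrosynthetic overview**
1. Target 13 comes from mono-methylenation of the C2-symmetric 8,14-diketone 12; 12 comes from Kolbe homocoupling (C11–C12 bond) of hydroxy keto acid 11.
2. Ring A of 11 is closed last, at C3–C4, by an iron-hydride HAT radical cyclization of an isopropenyl/aldehyde cyclohexene 9 (sets the gem-dimethyl group and the 3β-OH).
3. 9 comes from acid-mediated opening of the cyclobutane of pinane ketone 7: the CMe2 bridge carbon becomes C4 and the bridgehead becomes C5.
4. Key step: anionic oxy-Cope [3,3] rearrangement of allyl carbinol 3 (from (+)-verbenone) forms the C1–C10 bond and the C10 quaternary centre anti to the bridge; the enolate is trapped at C9 with bromoacetate.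
5. Ring order: ring B is the six-membered ring of verbenone (bought), ring A is then closed in each half, and the two halves are joined.

Assumption: (1R,5R)-(+)-verbenone is taken as purchasable (it is also one allylic oxidation from (+)-α-pinene). Atom labels C1–C12 in the text are those of the target.

**Step 1**
Reactants: 1 (1R,5R)-(+)-verbenone; 2 allylmagnesium bromide
Product: 3 (1R,2R,5R)-2-allyl-4,6,6-trimethylbicyclo[3.1.1]hept-3-en-2-ol
Conditions: allylMgBr (1.3 equiv), THF, −78 °C to 0 °C; H2O work-up
Reagents that add atoms: none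
Why: 1,2-Grignard addition to the enone carbonyl; the reagent attacks from the face opposite the CMe2 bridge, so the allyl group sits anti to the bridge and the hydroxyl syn to it.

**Step 2**
Reactants: 3 (1R,2R,5R)-2-allyl-4,6,6-trimethylbicyclo[3.1.1]hept-3-en-2-ol; 4 methyl bromoacetate
Product: 7 methyl 2-(4-allyl-4,6,6-trimethyl-2-oxobicyclo[3.1.1]heptan-3-yl)acetate, via potassium alkoxide 5 (not isolated), via potassium enolate 6 (not isolated)
Conditions: KH, 18-crown-6, THF, 0 °C to rt; then BrCH2CO2Me, −78 °C to 0 °C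
Reagents that add atoms: none
Why: Anionic oxy-Cope rearrangement ([3,3]-sigmatropic) moves the allyl group suprafacially to the β-carbon on the face anti to the bridge, which sets the C10 quaternary centre with methyl cis to the future C4; the regiodefined enolate is then C-alkylated at C9, the only enolisable position (its configuration is reset in step 6).

**Step 3**
Reactants: 7 methyl 2-(4-allyl-4,6,6-trimethyl-2-oxobicyclo[3.1.1]heptan-3-yl)acetate
Product: 8 methyl 2-[2-acetoxy-6-allyl-6-methyl-5-(prop-1-en-2-yl)cyclohex-2-en-1-yl]acetate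
Conditions: BF3·OEt2 (cat.), Zn(OAc)2, Ac2O, 0 °C to rt
Reagents that add atoms: acetic anhydride, CC(=O)OC(C)=O
Why: Lewis-acid-promoted E1-type fragmentation of the cyclobutyl ketone breaks the bond between the carbonyl α-carbon and the CMe2 carbon, giving an isopropenyl group on C5 and the enol acetate that masks C8; the C5 stereocentre is untouched and the terminal vinyl group is too poor a nucleophile to interfere.

**Step 4**
Reactants: 8 methyl 2-[2-acetoxy-6-allyl-6-methyl-5-(prop-1-en-2-yl)cyclohex-2-en-1-yl]acetate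
Product: 9 methyl 2-[2-acetoxy-6-methyl-6-(3-oxopropyl)-5-(prop-1-en-2-yl)cyclohex-2-en-1-yl]acetate
Conditions: PdCl2(PhCN)2, CuCl2·2H2O, AgNO2 (all cat.), O2 (1 atm), t-BuOH/MeNO2, rt
Reagents that add atoms: dioxygen, O=O
Why: Nitrite-modified (aldehyde-selective) Wacker oxidation attacks only the monosubstituted alkene at its terminal carbon, leaving the 1,1-disubstituted isopropenyl group and the enol acetate alone; no stereocentre is touched.

**Step 5**
Reactants: 9 methyl 2-[2-acetoxy-6-methyl-6-(3-oxopropyl)-5-(prop-1-en-2-yl)cyclohex-2-en-1-yl]acetate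
Product: 10 methyl 2-(2-acetoxy-6-hydroxy-5,5,8a-trimethyl-1,4,4a,5,6,7,8,8a-octahydronaphthalen-1-yl)acetate
Conditions: Fe(acac)3 (0.3 equiv), PhSiH3, EtOH, 60 °C, argon
Reagents that add atoms: none
Why: Iron-hydride HAT reductive radical cyclization (by analogy with alkene-tethered ketones): Markovnikov H-atom transfer to the isopropenyl group is followed by 6-exo closure of C4 onto the aldehyde through a chair with the oxygen equatorial, giving the gem-dimethyl group and the 3β-alcohol, with the trans ring fusion already fixed by C5 and C10.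

**Step 6**
Reactants: 10 methyl 2-(2-acetoxy-6-hydroxy-5,5,8a-trimethyl-1,4,4a,5,6,7,8,8a-octahydronaphthalen-1-yl)acetate
Product: 11 3β-hydroxy-8-oxo-13,14,15,16,17-pentanorlabdan-12-oic acid
Conditions: LiOH, THF/MeOH/H2O, 40 °C; then aq HCl to pH 3
Reagents that add atoms: lithium hydroxide, [Li+].[OH-]
Why: Saponification of the methyl ester and the enol acetate; the freed C8 ketone lets C9 equilibrate by enolisation to the equatorial arm (9α-H), the stable configuration next to the quaternary C10.

**Step 7**
Reactants: 11 3β-hydroxy-8-oxo-13,14,15,16,17-pentanorlabdan-12-oic acid (2 equiv)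
Product: 12 26,27-dinor-α-onocerin-8,14-dione
Conditions: Pt anode, Pt cathode, NaOMe (0.1 equiv), MeOH, constant current, 30 °C
Reagents that add atoms: none
Why: Kolbe electrolysis: anodic decarboxylation of the γ-keto acid and homocoupling of the primary C11 radicals form the central C11–C12 bond without touching any stereocentre.

**Step 8**
Reactants: 12 26,27-dinor-α-onocerin-8,14-dione
Product: 13 26-nor-8-oxo-α-onocerin
Conditions: Ph3PCH3Br, KOtBu (ylide limiting, about 1.1 equiv net), THF, 0 °C to 60 °C; aq NH4Cl
Reagents that add atoms: methyltriphenylphosphonium bromide, C[P+](c1ccccc1)(c1ccccc1)c1ccccc1.[Br-]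
Why: Wittig methylenation with limiting ylide converts one of the two equivalent hindered ketones (statistical, unreacted 12 recycled); free hydroxyls are tolerated and C9 stays in its thermodynamic configuration.

**Compound list**
1 | (1R,5R)-(+)-verbenone | CC1=CC(=O)[C@@H]2C[C@H]1C2(C)C | starting material
2 | allylmagnesium bromide | C=CC[Mg]Br | starting material
3 | (1R,2R,5R)-2-allyl-4,6,6-trimethylbicyclo[3.1.1]hept-3-en-2-ol (allyl anti to the CMe2 bridge, OH syn) | CC1=C[C@](O)(CC=C)[C@@H]2C[C@H]1C2(C)C | intermediate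
4 | methyl bromoacetate | COC(=O)CBr | starting material
5 | potassium alkoxide of 3 | CC1=C[C@]([O-])(CC=C)[C@@H]2C[C@H]1C2(C)C.[K+] | intermediate
6 | potassium 4-allyl-4,6,6-trimethylbicyclo[3.1.1]hept-2-en-2-olate (allyl anti to the CMe2 bridge) | C=CC[C@]1(C)C=C([O-])[C@@H]2C[C@H]1C2(C)C.[K+] | intermediate
7 | methyl 2-(4-allyl-4,6,6-trimethyl-2-oxobicyclo[3.1.1]heptan-3-yl)acetate (allyl and ester arm both anti to the CMe2 bridge) | C=CC[C@]1(C)[C@H](CC(=O)OC)C(=O)[C@@H]2C[C@H]1C2(C)C | intermediate
8 | methyl 2-[2-acetoxy-6-allyl-6-methyl-5-(prop-1-en-2-yl)cyclohex-2-en-1-yl]acetate (isopropenyl cis to the ring methyl, allyl trans to isopropenyl, ester arm cis to allyl) | C=CC[C@]1(C)[C@H](CC(=O)OC)C(OC(C)=O)=CC[C@H]1C(C)=C | intermediate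
9 | methyl 2-[2-acetoxy-6-methyl-6-(3-oxopropyl)-5-(prop-1-en-2-yl)cyclohex-2-en-1-yl]acetate (configuration as in 8) | O=CCC[C@]1(C)[C@H](CC(=O)OC)C(OC(C)=O)=CC[C@H]1C(C)=C | intermediate
10 | methyl 2-(2-acetoxy-6-hydroxy-5,5,8a-trimethyl-1,4,4a,5,6,7,8,8a-octahydronaphthalen-1-yl)acetate (trans-fused, 3β-OH cis to the angular methyl, C9 arm still α) | COC(=O)C[C@@H]1C(OC(C)=O)=CC[C@H]2C(C)(C)[C@@H](O)CC[C@]12C | intermediate
11 | 3β-hydroxy-8-oxo-13,14,15,16,17-pentanorlabdan-12-oic acid (5α-H, 9α-H, 10β-Me) | O=C(O)C[C@H]1C(=O)CC[C@H]2C(C)(C)[C@@H](O)CC[C@]12C | intermediate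
12 | 26,27-dinor-α-onocerin-8,14-dione (C2-symmetric bis-3β-hydroxy diketone, halves joined C11–C12) | O=C1CC[C@H]2C(C)(C)[C@@H](O)CC[C@]2(C)[C@H]1CC[C@H]1C(=O)CC[C@H]2C(C)(C)[C@@H](O)CC[C@]12C | intermediate
13 | 26-nor-8-oxo-α-onocerin | C=C1CC[C@H]2C(C)(C)[C@@H](O)CC[C@]2(C)[C@H]1CC[C@H]1C(=O)CC[C@H]2C(C)(C)[C@@H](O)CC[C@]12C | target

**Totals and risks**
Total step count: 8. Longest linear sequence: 8 steps (1 to 13).

Step 5 is the most uncertain: radical addition to an aldehyde is reversible, and the C3 selectivity rests only on a chair argument. The fallback sets out from 9 and returns at 10. The aldehyde is converted (NH2OH·HCl, pyridine; then Ac2O) into the nitrile F1. The same Fe(acac)3/PhSiH3 HAT conditions then close ring A onto the nitrile, and aqueous work-up hydrolyses the ketimine to the 3-ketone F2. LiAlH(OtBu)3 (THF, −40 °C) reduces F2 by axial hydride delivery to the equatorial 3β-alcohol 10, so C3 is set by ketone reduction instead of by the ring closure.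

Step 4 may give the methyl ketone or stall on this crowded substrate. The fallback sets out from 8 and returns at 9. The monosubstituted alkene is hydroborated with disiamylborane (THF, 0 °C), which reacts much more slowly with the isopropenyl group and the enol acetate. Oxidation of the borane with Me3NO gives the primary alcohol F3, and Dess–Martin periodinane/NaHCO3 then gives 9.

Step 8 is statistical and cannot exceed about half conversion to 13 per pass. The fallback sets out from 11 and returns at 13. Acid 11 is methylenated completely (excess Ph3PCH3Br/KOtBu) to the methylene acid F4. F4 is then co-electrolysed with a three- to fourfold excess of 11 under the step 7 conditions, so that cross-coupling to 13 dominates what forms from F4; the symmetric by-product 12 goes back to step 8.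

**Further compounds**
F1 | step 5 | methyl 2-[2-acetoxy-6-(2-cyanoethyl)-6-methyl-5-(prop-1-en-2-yl)cyclohex-2-en-1-yl]acetate | N#CCC[C@]1(C)[C@H](CC(=O)OC)C(OC(C)=O)=CC[C@H]1C(C)=C
F2 | step 5 | methyl 2-(2-acetoxy-5,5,8a-trimethyl-6-oxo-1,4,4a,5,6,7,8,8a-octahydronaphthalen-1-yl)acetate | COC(=O)C[C@@H]1C(OC(C)=O)=CC[C@H]2C(C)(C)C(=O)CC[C@]12C
F3 | step 4 | methyl 2-[2-acetoxy-6-(3-hydroxypropyl)-6-methyl-5-(prop-1-en-2-yl)cyclohex-2-en-1-yl]acetate | OCCC[C@]1(C)[C@H](CC(=O)OC)C(OC(C)=O)=CC[C@H]1C(C)=C
F4 | step 8 | 3β-hydroxy-13,14,15,16-tetranorlabd-8(17)-en-12-oic acid | C=C1CC[C@H]2C(C)(C)[C@@H](O)CC[C@]2(C)[C@H]1CC(=O)O
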